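**Plan**
- Cuts: first the four O–benzyl bonds. Then ring B is cut across C1–C2 and C5–C6. Last come the two acyl–oxygen bonds: ring A carbonyl to O4 of ring B, and the ring B C1 carbonyl to O4 of ring C.
- Enabling feature: ring B is an orsellinate (C1 carboxyl, C2 OH, C4 acyloxy, C6 methyl). Its C2–C5 therefore map onto an acetoacetate-derived 1,1,3-trioxygenated diene that already holds ring A on O4. C6–C1 map onto a but-2-ynoate that already holds ring C on its ester oxygen.
- Forward, left half: orcinol is taken to the ring A acid by formylation, benzylation, Baeyer–Villiger oxygenation, benzylation, a second formylation and oxidation. The acid is then turned into the enol ester and the silyl ketene acetal.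
- Forward, right half: orsellinic acid gives the ring C ynoate in three steps. Rings A and C are bought as arenes. Ring B is the only ring built, in the convergent cycloaddition/aromatisation, and hydrogenolysis ends the route.
- Stereochemistry: the target has none. The alkene geometries of the enol ester and the diene and the racemic ketal carbon of the cycloadduct all vanish when ring B aromatises.

Key step: step 12

Remark: the target has no stereocentre, stereogenic axis or configurable double bond. It is a single achiral compound, so no enantioselective step is needed. In every ring, C1 carries the carboxyl carbon, C2 the ortho oxygen and C6 the methyl group.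

**Step 1**
Reactants: 1 orcinol (5-methylbenzene-1,3-diol)
Product: 3 2,4-dihydroxy-6-methylbenzaldehyde, via iminium chloride 2 (not isolated)
Conditions: POCl3, DMF, 0 °C → rt; then ice-water
Reagents that add atoms: N,N-dimethylformamide, CN(C)C=O (formyl carbon); water, O (formyl oxygen)
Why: Vilsmeier–Haack formylation, in which the chloroiminium ion attacks the position ortho to one hydroxyl and para to the other, the usual site in resorcinols, and water hydrolyses 2 to the chelated aldehyde.

**Step 2**
Reactants: 3 2,4-dihydroxy-6-methylbenzaldehyde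
Product: 4 2,4-bis(benzyloxy)-6-methylbenzaldehyde
Conditions: BnBr, K2CO3, DMF, 60 °C
Reagents that add atoms: benzyl bromide, BrCc1ccccc1
Why: Williamson ether synthesis, where warm DMF suffices to alkylate the hydrogen-bonded C2 phenol as well and the aldehyde has no enolisable position.

**Step 3**
Reactants: 4 2,4-bis(benzyloxy)-6-methylbenzaldehyde
Product: 6 2,4-bis(benzyloxy)-6-methylphenol, via aryl formate 5 (not isolated)
Conditions: mCPBA, CH2Cl2, 0 °C → rt; then K2CO3 (cat.), MeOH, rt
Reagents that add atoms: 3-chloroperbenzoic acid, O=C(OO)c1cccc(Cl)c1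
Why: Baeyer–Villiger oxidation with a Dakin-type outcome, since the aryl group with ortho and para alkoxy donors migrates in the Criegee intermediate and formate 5 is removed by transesterification that leaves the benzyl ethers alone.

**Step 4**
Reactants: 6 2,4-bis(benzyloxy)-6-methylphenol
Product: 7 1,2,5-tris(benzyloxy)-3-methylbenzene
Conditions: BnBr, K2CO3, DMF, 60 °C
Reagents that add atoms: benzyl bromide, BrCc1ccccc1
Why: Williamson ether synthesis on a phenoxide that is flanked on both sides but still reacts readily with a primary benzylic halide.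

**Step 5**
Reactants: 7 1,2,5-tris(benzyloxy)-3-methylbenzene
Product: 9 2,4,5-tris(benzyloxy)-6-methylbenzaldehyde, via iminium chloride 8 (not isolated)
Conditions: POCl3, DMF, 0 → 70 °C; then H2O
Reagents that add atoms: N,N-dimethylformamide, CN(C)C=O (formyl carbon); water, O (formyl oxygen)
Why: Vilsmeier–Haack formylation at the free position next to the methyl group, which is para to one benzyloxy group and ortho to another, whereas the other free position is wedged between two benzyloxy groups; the same preference directs formylation of 3,5-dialkoxytoluenes.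

**Step 6**
Reactants: 9 2,4,5-tris(benzyloxy)-6-methylbenzaldehyde
Product: 10 2,4,5-tris(benzyloxy)-6-methylbenzoic acid
Conditions: NaClO2, NaH2PO4, 2-methylbut-2-ene, t-BuOH–THF–H2O, rt
Reagents that add atoms: sodium chlorite, [Na+].[O-]Cl=O
Why: Pinnick oxidation, which tolerates hindered, electron-rich aldehydes and benzyl ethers, with the alkene trapping hypochlorous acid before it can chlorinate the ring.

**Step 7**
Reactants: 10 2,4,5-tris(benzyloxy)-6-methylbenzoic acid; 11 methyl acetoacetate
Product: 13 methyl (E)-3-{[2,4,5-tris(benzyloxy)-6-methylbenzoyl]oxy}but-2-enoate, via acid chloride 12 (not isolated)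
Conditions: (COCl)2, DMF (cat.), CH2Cl2, 0 °C → rt, evaporate; then 11, Et3N, CH2Cl2, 0 °C → rt
Reagents that add atoms: oxalyl chloride, O=C(Cl)C(=O)Cl (supplies only the chlorine of 12)
Why: Acid chloride formation followed by O-acylation of a β-keto ester enolate, where an amine base without a chelating metal steers the hard, hindered aroyl chloride to the enolate oxygen; the E isomer drawn is expected to prevail, and the Z isomer is just as usable because the geometry is erased in step 8.

**Step 8**
Reactants: 13 methyl (E)-3-{[2,4,5-tris(benzyloxy)-6-methylbenzoyl]oxy}but-2-enoate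
Product: 15 (3Z)-4-[(tert-butyldimethylsilyl)oxy]-4-methoxybuta-1,3-dien-2-yl 2,4,5-tris(benzyloxy)-6-methylbenzoate, via lithium dienolate 14 (not isolated)
Conditions: LDA (1.05 equiv, commercial solution), THF, −78 °C; TBSOTf, −78 °C; pentane/cold aq NaHCO3 work-up, used without chromatography
Reagents that add atoms: tert-butyldimethylsilyl triflate, CC(C)(C)[Si](C)(C)OS(=O)(=O)C(F)(F)F; lithium diisopropylamide, [Li+].CC(C)[N-]C(C)C (supplies only the lithium of 14)
Why: Proposed new method: kinetic γ-deprotonation of an enoate and O-silylation of the dienolate is the standard entry to 1-alkoxy-1-silyloxybutadienes from 3-alkoxy- and 3-silyloxybut-2-enoates (closest known reaction type) but has not been shown with a 3-acyloxy group; it should carry over because the γ-methyl of (E)-13 lies cis to the ester carbonyl that guides the amide base, because the aroyl carbonyl is screened on both faces by the C2 benzyloxy and C6 methyl groups of ring A, because an acyl shift to the α- or γ-carbon would need a four-membered transition state, and because expulsion of the aroate towards the allenoate requires the C–O σ* orbital, which is orthogonal to the planar dienolate π system, so 14 should persist at −78 °C long enough to be trapped on oxygen by the fast, hard silyl triflate.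

**Step 9**
Reactants: 16 orsellinic acid (2,4-dihydroxy-6-methylbenzoic acid)
Product: 17 benzyl 2,4-dihydroxy-6-methylbenzoate
Conditions: BnBr, KHCO3, DMF, rt
Reagents that add atoms: benzyl bromide, BrCc1ccccc1
Why: SN2 alkylation of the carboxylate, since hydrogen carbonate deprotonates only the acid and leaves both phenols free, while room temperature avoids decarboxylation.

**Step 10**
Reactants: 17 benzyl 2,4-dihydroxy-6-methylbenzoate; 18 but-2-ynoic acid
Product: 19 benzyl 4-(but-2-ynoyloxy)-2-hydroxy-6-methylbenzoate
Conditions: DCC, DMAP (cat.), CH2Cl2, 0 °C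
Reagents that add atoms: none
Why: Steglich esterification at the C4 phenol only, because the C2 phenol is held in a hydrogen bond to the neighbouring ester carbonyl; ordinary depside couplings of orsellinates rest on the same selectivity.

**Step 11**
Reactants: 19 benzyl 4-(but-2-ynoyloxy)-2-hydroxy-6-methylbenzoate
Product: 20 benzyl 4-(but-2-ynoyloxy)-2-[(tert-butyldimethylsilyl)oxy]-6-methylbenzoate
Conditions: TBSOTf, 2,6-lutidine, CH2Cl2, 0 °C → rt
Reagents that add atoms: tert-butyldimethylsilyl triflate, CC(C)(C)[Si](C)(C)OS(=O)(=O)C(F)(F)F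
Why: Silyl ether formation with a silyl triflate and a non-nucleophilic base, which is strong enough for a chelated phenol, contains nothing that adds to the ynoate, and removes the last acidic proton that would quench ketene acetal 15.

**Step 12**
Reactants: 15 (3Z)-4-[(tert-butyldimethylsilyl)oxy]-4-methoxybuta-1,3-dien-2-yl 2,4,5-tris(benzyloxy)-6-methylbenzoate; 20 benzyl 4-(but-2-ynoyloxy)-2-[(tert-butyldimethylsilyl)oxy]-6-methylbenzoate
Product: 23 benzyl 2-hydroxy-4-{[2-hydroxy-6-methyl-4-({2,4,5-tris(benzyloxy)-6-methylbenzoyl}oxy)benzoyl]oxy}-6-methylbenzoate, via cycloadduct 21 (not isolated), via bis-silyl tridepside 22 (not isolated)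
Conditions: 15 (1 equiv), 20 (1.5 equiv), PhMe (ca. 2 M), activated 4 Å MS, BHT (cat.), sealed tube, 120 °C; filter, concentrate; then Et3N·3HF, THF, 0 °C → rt
Reagents that add atoms: none
Why: Proposed new method: a thermal, strongly polarised and probably asynchronous [4+2] cycloaddition joins the diene methylene (future C5) to the methyl-bearing β-carbon of the ynoate (C6) and the ketene acetal carbon (C2) to the α-carbon (C1), giving the 1,4-cyclohexadiene 21 with a methyl silyl ketal at C2; 1,4-loss of methanol (OMe from C2, H from C5) aromatises it to 22, and any remaining 21 collapses in the fluoride stage through the hemiketal and the dienone to the same phenol. The closest known reaction type is the Diels–Alder/aromatisation of 1-alkoxy-1,3-bis(silyloxy)-, 1,3-dialkoxy-1-silyloxy- and 1,1-dialkoxy-3-silyloxybutadienes with alk-2-ynoates, which gives 2,4-dioxygenated 6-alkylbenzoates; what has not been shown is a diene of this family with an acyl group on the C3 oxygen. Ring B closes in the intermolecular six-membered [4+2] mode, the four diene carbons adding across one π bond of the alkyne without a tether. The only new stereocentre, the ketal carbon of 21, arises racemic, needs no control and disappears on aromatisation. The step needs regioselectivity, which is secured because the two ketene acetal oxygens and the enol ester oxygen all polarise the diene towards its CH2 terminus, matching the electrophilic β-carbon of the ynoate, so the new hydroxyl and the methyl group end up on either side of the C1 ester. It also needs the ketene acetal to survive, which is secured by the absence of any acidic OH in 15 and 20, by sieves that take up methanol, and by the aryl rather than alkyl ynoate used in excess at high concentration to offset the weaker donor at C3; Et3N·3HF then frees both phenols without the basic conditions that would cleave the aryl esters.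

**Step 13**
Reactants: 23 benzyl 2-hydroxy-4-{[2-hydroxy-6-methyl-4-({2,4,5-tris(benzyloxy)-6-methylbenzoyl}oxy)benzoyl]oxy}-6-methylbenzoate
Product: 24 2-hydroxy-4-{[2-hydroxy-6-methyl-4-(2,4,5-trihydroxy-6-methylbenzoyloxy)benzoyl]oxy}-6-methylbenzoic acid (CNP0248995.0)
Conditions: H2 (1 atm), 10% Pd/C, EtOAc, rt; filtration under argon
Reagents that add atoms: none
Why: Catalytic hydrogenolysis of three benzyl ethers and one benzyl ester, to which depside aryl esters are inert in a non-nucleophilic solvent, with air excluded to protect the 1,2,4-trioxygenated ring A.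

**Compound list**
1 | orcinol (5-methylbenzene-1,3-diol) | Cc1cc(O)cc(O)c1 | starting material
2 | [(2,4-dihydroxy-6-methylphenyl)methylidene]dimethylammonium chloride (not isolated) | C[N+](C)=Cc1c(C)cc(O)cc1O.[Cl-] | intermediate
3 | 2,4-dihydroxy-6-methylbenzaldehyde | Cc1cc(O)cc(O)c1C=O | intermediate
4 | 2,4-bis(benzyloxy)-6-methylbenzaldehyde | Cc1cc(OCc2ccccc2)cc(OCc2ccccc2)c1C=O | intermediate
5 | 2,4-bis(benzyloxy)-6-methylphenyl formate (not isolated) | Cc1cc(OCc2ccccc2)cc(OCc2ccccc2)c1OC=O | intermediate
6 | 2,4-bis(benzyloxy)-6-methylphenol | Cc1cc(OCc2ccccc2)cc(OCc2ccccc2)c1O | intermediate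
7 | 1,2,5-tris(benzyloxy)-3-methylbenzene | Cc1cc(OCc2ccccc2)cc(OCc2ccccc2)c1OCc1ccccc1 | intermediate
8 | {[2,4,5-tris(benzyloxy)-6-methylphenyl]methylidene}dimethylammonium chloride (not isolated) | C[N+](C)=Cc1c(OCc2ccccc2)cc(OCc2ccccc2)c(OCc2ccccc2)c1C.[Cl-] | intermediate
9 | 2,4,5-tris(benzyloxy)-6-methylbenzaldehyde | O=Cc1c(OCc2ccccc2)cc(OCc2ccccc2)c(OCc2ccccc2)c1C | intermediate
10 | 2,4,5-tris(benzyloxy)-6-methylbenzoic acid | O=C(O)c1c(OCc2ccccc2)cc(OCc2ccccc2)c(OCc2ccccc2)c1C | intermediate
11 | methyl acetoacetate | COC(=O)CC(C)=O | starting material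
12 | 2,4,5-tris(benzyloxy)-6-methylbenzoyl chloride (not isolated) | O=C(Cl)c1c(OCc2ccccc2)cc(OCc2ccccc2)c(OCc2ccccc2)c1C | intermediate
13 | methyl (E)-3-{[2,4,5-tris(benzyloxy)-6-methylbenzoyl]oxy}but-2-enoate | C/C(OC(=O)c1c(OCc2ccccc2)cc(OCc2ccccc2)c(OCc2ccccc2)c1C)=C\C(=O)OC | intermediate
14 | lithium dienolate of 13 (not isolated) | C=C(OC(=O)c1c(OCc2ccccc2)cc(OCc2ccccc2)c(OCc2ccccc2)c1C)/C=C(/OC)[O-].[Li+] | intermediate
15 | (3Z)-4-[(tert-butyldimethylsilyl)oxy]-4-methoxybuta-1,3-dien-2-yl 2,4,5-tris(benzyloxy)-6-methylbenzoate (the 3E isomer would react alike) | C=C(OC(=O)c1c(OCc2ccccc2)cc(OCc2ccccc2)c(OCc2ccccc2)c1C)/C=C(/OC)O[Si](C)(C)C(C)(C)C | intermediate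
16 | orsellinic acid (2,4-dihydroxy-6-methylbenzoic acid) | Cc1cc(O)cc(O)c1C(=O)O | starting material
17 | benzyl 2,4-dihydroxy-6-methylbenzoate | Cc1cc(O)cc(O)c1C(=O)OCc1ccccc1 | intermediate
18 | but-2-ynoic acid | CC#CC(=O)O | starting material
19 | benzyl 4-(but-2-ynoyloxy)-2-hydroxy-6-methylbenzoate | CC#CC(=O)Oc1cc(C)c(C(=O)OCc2ccccc2)c(O)c1 | intermediate
20 | benzyl 4-(but-2-ynoyloxy)-2-[(tert-butyldimethylsilyl)oxy]-6-methylbenzoate | CC#CC(=O)Oc1cc(C)c(C(=O)OCc2ccccc2)c(O[Si](C)(C)C(C)(C)C)c1 | intermediate
21 | cyclohexa-1,4-diene cycloadduct with a methyl silyl ketal at ring B C2, racemic (not isolated) | COC1(O[Si](C)(C)C(C)(C)C)C=C(OC(=O)c2c(OCc3ccccc3)cc(OCc3ccccc3)c(OCc3ccccc3)c2C)CC(C)=C1C(=O)Oc1cc(C)c(C(=O)OCc2ccccc2)c(O[Si](C)(C)C(C)(C)C)c1 | intermediate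
22 | tridepside benzyl ester with TBS ethers on ring B O2 and ring C O2 (not isolated) | Cc1cc(OC(=O)c2c(OCc3ccccc3)cc(OCc3ccccc3)c(OCc3ccccc3)c2C)cc(O[Si](C)(C)C(C)(C)C)c1C(=O)Oc1cc(C)c(C(=O)OCc2ccccc2)c(O[Si](C)(C)C(C)(C)C)c1 | intermediate
23 | benzyl 2-hydroxy-4-{[2-hydroxy-6-methyl-4-({2,4,5-tris(benzyloxy)-6-methylbenzoyl}oxy)benzoyl]oxy}-6-methylbenzoate | Cc1cc(OC(=O)c2c(OCc3ccccc3)cc(OCc3ccccc3)c(OCc3ccccc3)c2C)cc(O)c1C(=O)Oc1cc(C)c(C(=O)OCc2ccccc2)c(O)c1 | intermediate
24 | 2-hydroxy-4-{[2-hydroxy-6-methyl-4-(2,4,5-trihydroxy-6-methylbenzoyloxy)benzoyl]oxy}-6-methylbenzoic acid (CNP0248995.0) | Cc1cc(OC(=O)c2c(C)cc(OC(=O)c3c(O)cc(O)c(O)c3C)cc2O)cc(O)c1C(=O)O | target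

**Step count**
Total step count: 13. Longest linear sequence: 10 (steps 1–8, 12, 13). The ring C branch (steps 9–11) joins at step 12.

**Steps most likely to fail**

Step 12 is the riskiest.
- The acyl group on the C3 oxygen weakens the diene, and the ynoate β-carbon is methyl-substituted, so the cycloaddition may be slower than thermal decay of the ketene acetal. Decay could occur by protonation by released methanol, by an O-to-C silyl shift, or by [2+2] addition at the ketene acetal double bond.
- Loss of silanol in place of methanol would leave ring B O2 methylated, and hydrogenolysis cannot undo that.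
- The fallback uses known chemistry. It sets out from 11, 20 and 10 and returns at 23.
- Compound 11 is silylated (TMSCl, Et3N) to methyl (E)-3-(trimethylsilyloxy)but-2-enoate F1.
- LDA/TMSCl then gives 1-methoxy-1,3-bis(trimethylsilyloxy)buta-1,3-diene F2. This is a much more electron-rich diene of a class whose cycloaddition/aromatisation with alk-2-ynoates is established.
- Heating F2 with 20 in toluene gives the cycloadduct F3. Et3N·3HF converts F3 into the ring B–ring C didepside benzyl 4-[(2,4-dihydroxy-6-methylbenzoyl)oxy]-2-hydroxy-6-methylbenzoate F4.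
- The only unchelated phenol of F4, ring B O4, is then esterified with acid 10 (DCC, toluene). This is the ordinary depside coupling, and it gives 23.

Step 8 comes second.
- The dienolate may fragment by loss of the aroate.
- The amide base may attack the enol ester or its β-carbon.
- The ring A C6 methyl group may be deprotonated laterally.
- Silylation may go to carbon.
- The fallback uses known chemistry. It sets out from 10, 3 and 17 and returns at 23. It takes ring B from the orcinol-derived aldehyde, so no enol ester ever meets a strong base.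
- The unchelated C4 phenol of 3 is esterified with 10 (DCC, cat. DMAP) to give 4-formyl-3-hydroxy-5-methylphenyl 2,4,5-tris(benzyloxy)-6-methylbenzoate F5.
- Pinnick oxidation gives 2-hydroxy-6-methyl-4-{[2,4,5-tris(benzyloxy)-6-methylbenzoyl]oxy}benzoic acid F6.
- DCC-mediated esterification of F6 with the C4 phenol of 17 gives 23.

Step 7 comes third.
- The hindered aroyl chloride may react sluggishly.
- Acylation may occur at the acetoacetate α-carbon.
- The ortho benzyl ether may be lost while the chloride is made.
- The fallback reverses the polarity, so the hindered partner acts as the oxygen nucleophile. It sets out from 10 and returns at 15.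
- Gold(I)-catalysed anti hydroacyloxylation (Ph3PAuCl/AgOTf, toluene) adds acid 10 to the β-carbon of commercial methyl but-2-ynoate. This gives methyl (Z)-3-{[2,4,5-tris(benzyloxy)-6-methylbenzoyl]oxy}but-2-enoate F7.
- Under the conditions of step 8, with DMPU as cosolvent because the γ-methyl is now trans to the ester, F7 gives the same dienolate 14 and hence 15.

**Further compounds**
F1 | step 12 | methyl (E)-3-(trimethylsilyloxy)but-2-enoate | C/C(O[Si](C)(C)C)=C\C(=O)OC
F2 | step 12 | (1Z)-1-methoxy-1,3-bis(trimethylsilyloxy)buta-1,3-diene | C=C(O[Si](C)(C)C)/C=C(/OC)O[Si](C)(C)C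
F3 | step 12 | cyclohexa-1,4-diene cycloadduct of F2 and 20, racemic | COC1(O[Si](C)(C)C)C=C(O[Si](C)(C)C)CC(C)=C1C(=O)Oc1cc(C)c(C(=O)OCc2ccccc2)c(O[Si](C)(C)C(C)(C)C)c1
F4 | step 12 | benzyl 4-[(2,4-dihydroxy-6-methylbenzoyl)oxy]-2-hydroxy-6-methylbenzoate | Cc1cc(O)cc(O)c1C(=O)Oc1cc(C)c(C(=O)OCc2ccccc2)c(O)c1
F5 | step 8 | 4-formyl-3-hydroxy-5-methylphenyl 2,4,5-tris(benzyloxy)-6-methylbenzoate | Cc1cc(OC(=O)c2c(OCc3ccccc3)cc(OCc3ccccc3)c(OCc3ccccc3)c2C)cc(O)c1C=O
F6 | step 8 | 2-hydroxy-6-methyl-4-{[2,4,5-tris(benzyloxy)-6-methylbenzoyl]oxy}benzoic acid | Cc1cc(OC(=O)c2c(OCc3ccccc3)cc(OCc3ccccc3)c(OCc3ccccc3)c2C)cc(O)c1C(=O)O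
F7 | step 7 | methyl (Z)-3-{[2,4,5-tris(benzyloxy)-6-methylbenzoyl]oxy}but-2-enoate | C/C(OC(=O)c1c(OCc2ccccc2)cc(OCc2ccccc2)c(OCc2ccccc2)c1C)=C/C(=O)OC
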